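The numbers are made up, and the outcome is calculated.

Tetra adduct comes from the last of 4 couplings on substrate, and triple product, one coupling short of it, can instead be taken by capture agent. Each coupling costs one coupling partner.

in all of them: substrate 0.0050 M; coupling partner 0.900 equiv; capture agent 0.250 mM; time 40 s

| run | temperature |
|---|---|
| ash | 100 °C |
| larch | 140 °C |
| maple | 120 °C |
| cedar | 80 °C |

* the flask with the highest share of tetra adduct in all that became tetra adduct or trapped intermediate ("all alike" if they lie within 1.5 percentage points) (ash / larch / maple / cedar / all alike)
* share of tetra adduct in all that became tetra adduct or trapped intermediate, ash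
* share of tetra adduct in all that became tetra adduct or trapped intermediate, larch
* share of tetra adduct in all that became tetra adduct or trapped intermediate, maple
* share of tetra adduct in all that became tetra adduct or trapped intermediate, cedar

- the list of constants is for 100 °C, to be carried to other temperatures by the activation energies

    coupling partner + triple product → tetra adduct + released group (k1 = 110 M⁻¹ s⁻¹, Ea1 = 39.0 kJ mol⁻¹)
    triple product + capture agent → trapped intermediate (k2 = 15 M⁻¹ s⁻¹, Ea2 = 45.0 kJ mol⁻¹)
    coupling partner + bis adduct → triple product + released group (k3 = 140 M⁻¹ s⁻¹, Ea3 = 45.0 kJ mol⁻¹)
    coupling partner + mono adduct → bis adduct + released group (k4 = 240 M⁻¹ s⁻¹, Ea4 = 36.0 kJ mol⁻¹)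
    substrate + coupling partner → mono adduct + released group (k5 = 110 M⁻¹ s⁻¹, Ea5 = 39.0 kJ mol⁻¹)
    (constants at 100 °C)

We solve the two ends separately and join them. Coupling partner, at 0.900 equiv, is the limiting reagent. In ash it meets substrate on a clock of 2.02 s, while a fresh charge of capture agent takes triple product on a clock of 267 s, so coupling ends far sooner and tetra adduct then stops growing.

For the slow end we use the capture number, the rate constant of capture at the flask's temperature (15 M⁻¹ s⁻¹ at 100 °C, 45.0 kJ mol⁻¹) times the starting capture agent times the time, a pseudo-first-order count. It comes to 0.0660 in cedar, 0.150 in ash, 0.314 in maple and 0.611 in larch.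

Capture agent thins as it works, so we take the part of the triple product captured as n/(1+n), which gives 37.9% in larch and 6.19% in cedar. If coupling leaves like amounts in the 4 flasks, cedar keeps the highest tetra adduct share. Our reckoning stops at this order and gives no shares.

The forecast names cedar, with 80% for cedar, 65% for ash, 50% for maple and 40% for larch. Its ground: "Once the coupling partner (0.9 equiv) is spent, within seconds, the tetra adduct stops forming".

The flasks give cedar as highest, with 80.2% for cedar, 64.8% for ash, 50.3% for maple and 39.8% for larch.

Larch reads 39.8%, and that share has moved by 5 points at 1.02 equiv of coupling partner or at 0.324 mM of capture agent, other amounts and the time held. At 40.0 s larch holds 2.55% trapped intermediate beside 4.88% triple product, so trapped intermediate is 34.3% of the two, against our 37.9%. Read at 1.5 min, the same larch flask has capture number 1.37, which gives a part of 57.9%. It holds 3.71% trapped intermediate beside 3.72% triple product, a part of 49.9%, and its share is 31.2%.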